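**Strategy**

The route rests on one disconnection: the bond between the second and third carbons (C2'–C3') of the unbranched henicosyl chain on C3 of the pyrrole ring. Because this chain is a plain run of CH2 groups with no heteroatom or stereocentre, the bond can be made by joining two primary radicals in a crossed Kolbe electrolysis. In one operation this removes two CO2H groups and joins a two-carbon ring-bound stub to a C19 fragment from inexpensive icosanoic acid. The electrolysis substrate is the N-tosyl pyrrole-2-carboxylate carrying a CH2CH2CO2H arm on C3, reached by a Heck reaction and a hydrogenation; detosylation then gives the target.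

Key step: step 4

Remark on the chemistry: the acrylate partner is used as its benzyl ester, so that one hydrogenation both saturates the alkene and frees the acid. The bromopyrrole ester, benzyl acrylate and icosanoic acid are assumed to be catalogue compounds. The target has no stereocentre.

**Route**

Step 1
Reactants: 1 methyl 3-bromo-1H-pyrrole-2-carboxylate
Product: 3 methyl 3-bromo-1-tosyl-1H-pyrrole-2-carboxylate, via bromopyrrolide sodium salt 2 (not isolated)
Conditions: NaH (1.2 equiv), THF, 0 °C; then TsCl (1.2 equiv), 0 °C to rt
Reagents that add atoms: sodium hydride, [Na+].[H-] (its sodium stays only in 2); p-toluenesulfonyl chloride (TsCl), Cc1ccc(cc1)S(=O)(=O)Cl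
Why: The N–H, acidified by the C2 ester, is deprotonated irreversibly and the anion is sulfonylated on nitrogen (N-sulfonylation); the C–Br bond and the ester are inert.

Step 2
Reactants: 3 methyl 3-bromo-1-tosyl-1H-pyrrole-2-carboxylate; 4 benzyl acrylate
Product: 5 methyl 3-[(E)-3-(benzyloxy)-3-oxoprop-1-en-1-yl]-1-tosyl-1H-pyrrole-2-carboxylate
Conditions: Pd(OAc)2 (5 mol%), P(o-tol)3 (10 mol%), Et3N (2 equiv), DMF, 100 °C
Reagents that add atoms: none
Why: Mizoroki–Heck reaction: zerovalent palladium formed in situ inserts into the electron-poor C3–Br bond, then syn-carbopalladation at the unsubstituted acrylate terminus and syn-β-hydride elimination should give the E-alkene, whose geometry is erased in the next step.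

Step 3
Reactants: 5 methyl 3-[(E)-3-(benzyloxy)-3-oxoprop-1-en-1-yl]-1-tosyl-1H-pyrrole-2-carboxylate
Product: 7 3-[2-(methoxycarbonyl)-1-tosyl-1H-pyrrol-3-yl]propanoic acid, via saturated benzyl ester 6 (not isolated)
Conditions: H2 (1 atm), 10% Pd/C, EtOAc–MeOH (1:1), rt
Reagents that add atoms: none
Why: Catalytic hydrogenation saturates the conjugated alkene and then hydrogenolyses the benzylic C–O bond in the same flask; the sulfonamide, the methyl ester and the electron-poor pyrrole ring should not be touched.

Step 4
Reactants: 7 3-[2-(methoxycarbonyl)-1-tosyl-1H-pyrrol-3-yl]propanoic acid; 8 icosanoic acid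
Product: 9 methyl 3-henicosyl-1-tosyl-1H-pyrrole-2-carboxylate
Conditions: 8 (6 equiv), KOH (ca. 5 mol% of total acid), MeOH, 50 °C, Pt anode/Pt cathode, undivided cell, constant current (ca. 0.25 A cm-2), periodic polarity reversal, stopped while still weakly acidic
Reagents that add atoms: none
Why: Mixed Kolbe electrolysis: at the platinum anode each carboxylate gives up one electron and loses CO2, and the two primary radicals so formed (ring–CH2CH2• and nonadecyl•) combine in the electrode layer to make the C2'–C3' bond of the chain, while protons are reduced to H2 at the cathode. The closest known reaction type is the crossed Kolbe coupling of a functionalised acid with an excess of a simple fatty acid in partly neutralised methanol. No ring is closed and no stereocentre is formed. Three selectivities are needed: carboxylate oxidation must outrun oxidation of the heteroarene, which the N-sulfonyl and C2 ester groups secure by making the pyrrole ring electron-poor; the ring-side radical must couple and not be oxidised on to a cation, which is favoured because it is an unstabilised primary radical one CH2 away from the ring and because smooth platinum, high current density and a weakly acidic medium favour the one-electron path; and cross-coupling must beat homo-coupling of 7, which the sixfold excess of 8 secures on statistical grounds. Stopping before the electrolyte turns basic keeps the N-tosyl group in place, and the hydrocarbon dimer of 8 and the bis-pyrrole dimer differ strongly in polarity from 9 and should be removed on silica.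

Step 5
Reactants: 9 methyl 3-henicosyl-1-tosyl-1H-pyrrole-2-carboxylate
Product: 11 methyl 3-henicosyl-1H-pyrrole-2-carboxylate (target), via henicosylpyrrolide sodium salt 10 (not isolated)
Conditions: NaOMe (5 equiv), MeOH–THF (1:1), rt to 40 °C; then AcOH
Reagents that add atoms: sodium methoxide, [Na+].[O-]C (its sodium stays only in 10)
Why: Nucleophilic N-desulfonylation: methoxide attacks the sulfonyl sulfur and expels the ester-stabilised pyrrolide, exchange at the methyl ester is degenerate in methanol, and the acid quench protonates nitrogen; THF keeps the waxy substrate in solution.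

**Compound list**

1 | methyl 3-bromo-1H-pyrrole-2-carboxylate | COC(=O)c1[nH]ccc1Br | starting material
2 | sodium 3-bromo-2-(methoxycarbonyl)pyrrol-1-ide | COC(=O)c1[n-]ccc1Br.[Na+] | intermediate
3 | methyl 3-bromo-1-tosyl-1H-pyrrole-2-carboxylate | COC(=O)c1c(Br)ccn1S(=O)(=O)c1ccc(C)cc1 | intermediate
4 | benzyl acrylate | C=CC(=O)OCc1ccccc1 | starting material
5 | methyl 3-[(E)-3-(benzyloxy)-3-oxoprop-1-en-1-yl]-1-tosyl-1H-pyrrole-2-carboxylate | COC(=O)c1c(/C=C/C(=O)OCc2ccccc2)ccn1S(=O)(=O)c1ccc(C)cc1 | intermediate
6 | methyl 3-[3-(benzyloxy)-3-oxopropyl]-1-tosyl-1H-pyrrole-2-carboxylate | COC(=O)c1c(CCC(=O)OCc2ccccc2)ccn1S(=O)(=O)c1ccc(C)cc1 | intermediate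
7 | 3-[2-(methoxycarbonyl)-1-tosyl-1H-pyrrol-3-yl]propanoic acid | COC(=O)c1c(CCC(=O)O)ccn1S(=O)(=O)c1ccc(C)cc1 | intermediate
8 | icosanoic acid | CCCCCCCCCCCCCCCCCCCC(=O)O | starting material
9 | methyl 3-henicosyl-1-tosyl-1H-pyrrole-2-carboxylate | CCCCCCCCCCCCCCCCCCCCCc1ccn(S(=O)(=O)c2ccc(C)cc2)c1C(=O)OC | intermediate
10 | sodium 3-henicosyl-2-(methoxycarbonyl)pyrrol-1-ide | CCCCCCCCCCCCCCCCCCCCCc1cc[n-]c1C(=O)OC.[Na+] | intermediate
11 | methyl 3-henicosyl-1H-pyrrole-2-carboxylate | CCCCCCCCCCCCCCCCCCCCCc1cc[nH]c1C(=O)OC | target

**Step count**

Total steps: 5. Longest linear sequence: 5 steps (from 1 to 11).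

**Steps most likely to fail**

1. Step 4 (mixed Kolbe electrolysis). The ring-side radical may be oxidised further and trapped by methanol or lose a proton. The heteroarene may be oxidised in competition with the carboxylate. The waxy hydrocarbon may foul the anode, and much of 7 may be lost to homo-coupling. The fallback builds the chain by olefin cross-metathesis and sets out from 3. Stille coupling of 3 with allyltributylstannane (Pd(PPh3)4, toluene, 100 °C) should give methyl 3-allyl-1-tosyl-1H-pyrrole-2-carboxylate F1. Cross-metathesis of this with an excess of 1-icosene (second-generation Grubbs catalyst, RuCl2(=CHPh)(H2IMes)(PCy3), CH2Cl2, 40 °C, with 1,4-benzoquinone to suppress double-bond migration) should give methyl 3-[(E)-henicos-2-en-1-yl]-1-tosyl-1H-pyrrole-2-carboxylate F2, for which either alkene geometry serves. Hydrogenation (H2, 10% Pd/C, EtOAc) then brings the material back to the route at 9.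

2. Step 2 (Heck reaction). Oxidative addition at the C3–Br bond next to the ester may be slow, so that protodebromination, loss of the N-sulfonyl group in hot amine/DMF or oligomerisation of the acrylate take over. The fallback replaces the alkene insertion by an sp2–sp3 Negishi coupling and sets out from 3. Benzyl 3-bromopropanoate is converted with zinc dust and LiCl in THF into [3-(benzyloxy)-3-oxopropyl]zinc bromide F3. Coupling of this with 3 (Pd(OAc)2, SPhos, THF, 50 °C) should give the saturated benzyl ester directly, so the route is rejoined at 6, which is then isolated and hydrogenolysed to 7 under the conditions of step 3.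

3. Step 5 (detosylation). The freed ring nitrogen may be methylated by the sulfonate ester co-product, the waxy substrate may react sluggishly, and adventitious water may saponify the ester. The fallback sets out from 9 and cleaves the S–N bond reductively by electron transfer instead of by nucleophilic attack at sulfur: magnesium turnings in MeOH–THF under sonication at rt, then aqueous NH4Cl, should give 11 directly, with a sulfinate as the leaving fragment and no alkylating agent formed. No new compound is made on this way (F0).

**Further compounds**

F1 | step 4 | methyl 3-allyl-1-tosyl-1H-pyrrole-2-carboxylate | C=CCc1ccn(S(=O)(=O)c2ccc(C)cc2)c1C(=O)OC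
F2 | step 4 | methyl 3-[(E)-henicos-2-en-1-yl]-1-tosyl-1H-pyrrole-2-carboxylate | CCCCCCCCCCCCCCCCCC/C=C/Cc1ccn(S(=O)(=O)c2ccc(C)cc2)c1C(=O)OC
F3 | step 2 | [3-(benzyloxy)-3-oxopropyl]zinc bromide | O=C(CC[Zn]Br)OCc1ccccc1
F0 | step 5 | none | none
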